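**Retrosynthetic overview**

1. The route rests on one feature of ring A (the carbocycle C1–C10): the oxygens on C2 and on C14 (the exocyclic carbon on C10) are 1,4-related across the C1=C10 double bond and trans on it. Both C–O bonds are therefore made by palladium-catalysed 1,4-diacetoxylation of the C14=C10–C1=C2 diene of 22, and a lipase then frees the primary C14 alcohol.
2. 22 comes from methacrylation of C8–OH and from ring B (the γ-lactone O–C6–C7–C11–C12), closed by carbonylation of a C11 vinyl bromide onto C6–OH. The lactone is made only after ring A is closed, so that no acrylate-type alkene is present during metathesis.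
3. Ring A is closed at C1=C2 by diene–ene ring-closing metathesis; the 2-substituted butadiene comes from ethylene cross-metathesis of the terminal alkyne C10≡C1.
4. C6–C7 is made by anti-selective Nozaki–Hiyama coupling of 2-bromoallylic bromide 9 (C7–C9 from (S)-glycidol, C10/C1 from acetylide, C11/C13 from a bromo ylide) with cis-dienal 15 (from but-2-yn-1-ol and an allylstannane).
5. Order of ring formation: ring A first, then ring B; C12 comes from CO and C14 from ethylene.

Key step: step 16

Remark: atoms carry germacrane numbers throughout (C13 exocyclic on C11, C15 on C4), α/β refer to the flat drawing in which the C8 ester is β, and it is assumed that the twisted ring diene of 22 still reacts as a 1,3-diene toward palladium.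

Step 1
Reactants: 1 (S)-glycidol; 2 lithium acetylide–ethylenediamine complex LiC≡CH·H2NCH2CH2NH2
Product: 3 (2R)-pent-4-yne-1,2-diol
Conditions: 2 (3 equiv), DMSO, 0 °C to rt; aq NH4Cl
Reagents that add atoms: none
Why: SN2 opening of the epoxide at its unsubstituted carbon by acetylide leaves the carbinol stereocentre (later C8) untouched, and a Payne rearrangement of the glycidol alkoxide would be degenerate, so the configuration of 1 is carried over.

Step 2
Reactants: 3 (2R)-pent-4-yne-1,2-diol
Product: 4 (4R)-4,5-bis(triethylsilyloxy)pent-1-yne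
Conditions: Et3SiCl, imidazole, DMF, 0 °C to rt
Reagents that add atoms: chlorotriethylsilane CC[Si](Cl)(CC)CC
Why: Silyl ether formation on both hydroxyl groups, with no change at the stereocentre.

Step 3
Reactants: 4 (4R)-4,5-bis(triethylsilyloxy)pent-1-yne
Product: 5 (2R)-2-(triethylsilyloxy)pent-4-ynal
Conditions: (COCl)2, DMSO, CH2Cl2, −78 to −30 °C; Et3N, −78 to 0 °C
Reagents that add atoms: none
Why: Swern oxidation of a bis-triethylsilyl ether, in which the chlorosulfonium salt cleaves the less hindered primary silyl ether and oxidises it to the aldehyde while the secondary silyl ether stays; the α-silyloxy aldehyde is used at once so that C8 does not epimerise.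

Step 4
Reactants: 5 (2R)-2-(triethylsilyloxy)pent-4-ynal; 6 ethyl 2-bromo-2-(triphenyl-λ5-phosphanylidene)acetate
Product: 7 ethyl (2Z,4R)-2-bromo-4-(triethylsilyloxy)hept-2-en-6-ynoate
Conditions: CH2Cl2, 0 °C to rt
Reagents that add atoms: none
Why: Wittig olefination with a stabilised α-bromo ylide should give mainly the (Z)-α-bromo enoate (bromine cis to C8) under neutral conditions that do not epimerise the aldehyde, and a minor alkene isomer can be carried along because the allylchromium reagent of step 10 equilibrates.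

Step 5
Reactants: 7 ethyl (2Z,4R)-2-bromo-4-(triethylsilyloxy)hept-2-en-6-ynoate
Product: 8 (2Z,4R)-2-bromo-4-(triethylsilyloxy)hept-2-en-6-yn-1-ol
Conditions: i-Bu2AlH (2.2 equiv), CH2Cl2, −78 °C; aq potassium sodium tartrate
Reagents that add atoms: none
Why: 1,2-Reduction of the conjugated ester by i-Bu2AlH at low temperature should give the allylic alcohol and leave the vinyl bromide, the alkyne and the silyl ether alone.

Step 6
Reactants: 8 (2Z,4R)-2-bromo-4-(triethylsilyloxy)hept-2-en-6-yn-1-ol
Product: 9 (4R,5Z)-6,7-dibromo-4-(triethylsilyloxy)hept-5-en-1-yne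
Conditions: CBr4, PPh3, CH2Cl2, 0 °C
Reagents that add atoms: tetrabromomethane BrC(Br)(Br)Br
Why: Appel bromination converts the primary allylic alcohol into the bromide by SN2 displacement of the oxyphosphonium group, without allylic transposition and without touching C8.

Step 7
Reactants: 10 but-2-yn-1-ol
Product: 12 (2Z)-3-iodobut-2-en-1-ol, via cyclic alkenylaluminate 11 (not isolated)
Conditions: NaAlH2(OCH2CH2OMe)2, THF, 0 °C to rt; then I2, −78 to 0 °C
Reagents that add atoms: iodine [I][I]
Why: Hydroxyl-directed trans-hydroalumination of the propargylic alcohol puts aluminium on the methyl-bearing carbon in a five-membered chelate, and iodinolysis with retention gives the vinyl iodide with iodine cis to the hydroxymethyl group, which fixes the later ring-cis C4=C5 geometry.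

Step 8
Reactants: 12 (2Z)-3-iodobut-2-en-1-ol; 13 allyltributylstannane
Product: 14 (2Z)-3-methylhexa-2,5-dien-1-ol
Conditions: Pd2(dba)3 (2.5 mol %), AsPh3 (10 mol %), NMP, 40 °C
Reagents that add atoms: none
Why: Stille coupling of the vinyl iodide with the allylstannane proceeds with retention of alkene geometry, so the allyl group ends up cis to the hydroxymethyl group in the skipped diene.

Step 9
Reactants: 14 (2Z)-3-methylhexa-2,5-dien-1-ol
Product: 15 (2Z)-3-methylhexa-2,5-dienal
Conditions: MnO2 (15 equiv), CH2Cl2, 0 °C to rt; used without storage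
Reagents that add atoms: none
Why: Oxidation of the allylic alcohol with MnO2 under neutral conditions should give the cis enal without isomerisation to the trans isomer.

Step 10
Reactants: 9 (4R,5Z)-6,7-dibromo-4-(triethylsilyloxy)hept-5-en-1-yne; 15 (2Z)-3-methylhexa-2,5-dienal
Product: 17 (4Z,6R,7S,8R)-7-(1-bromoethenyl)-4-methyl-8-(triethylsilyloxy)undeca-1,4-dien-10-yn-6-ol, via allylchromium dichloride 16 (not isolated)
Conditions: CrCl2 (4 equiv), THF, 0 °C to rt; 15 (1.3 equiv)
Reagents that add atoms: none
Why: Nozaki–Hiyama allylation, in which divalent chromium inserts only into the allylic C–Br bond (the vinylic bromide is inert without a nickel salt) and the γ-substituted allylchromium reagent adds to the aldehyde at C7 through a closed chair transition state with both substituents equatorial, which sets C6 and C7 anti (the later trans lactone), while the aldehyde is expected on the allyl face anti to the C9 methylene of the C8 stereocentre, whose hydrogen lies in the allyl plane next to bromine (allylic 1,3-strain) and whose small silyloxy oxygen sits on the aldehyde side, which sets C7 relative to C8.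

Step 11
Reactants: 17 (4Z,6R,7S,8R)-7-(1-bromoethenyl)-4-methyl-8-(triethylsilyloxy)undeca-1,4-dien-10-yn-6-ol
Product: 18 (4Z,6R,7S,8R)-7-(1-bromoethenyl)-4-methyl-10-methylidene-8-(triethylsilyloxy)dodeca-1,4,11-trien-6-ol
Conditions: second-generation Grubbs catalyst RuCl2(=CHPh)(PCy3)(H2IMes) (5 mol %), ethylene (1 atm), CH2Cl2, rt
Reagents that add atoms: ethylene C=C
Why: Enyne cross-metathesis of the terminal alkyne with ethylene gives the 2-substituted buta-1,3-diene, and under ethylene the ruthenium methylidene is the resting carbene, so ring closure is held back and the 2-bromoalkene and the trisubstituted alkene take no part.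

Step 12
Reactants: 18 (4Z,6R,7S,8R)-7-(1-bromoethenyl)-4-methyl-10-methylidene-8-(triethylsilyloxy)dodeca-1,4,11-trien-6-ol
Product: 19 (1R,2Z,5Z,9R,10S)-10-(1-bromoethenyl)-3-methyl-7-methylidene-9-(triethylsilyloxy)cyclodeca-2,5-dien-1-ol
Conditions: second-generation Grubbs catalyst RuCl2(=CHPh)(PCy3)(H2IMes) (10 mol %, in portions), toluene (1 mM), 80 °C, argon stream
Reagents that add atoms: none
Why: Ring-closing metathesis between the monosubstituted diene terminus (C1) and the allyl group (C2) with loss of ethylene closes the ten-membered ring A, the new C1=C2 bond being expected ring-cis because a trans alkene flanked by the sp2 carbon C10 and one methylene away from the cis C4=C5 bond would be strongly strained, and the 2-bromoalkene, a poor metathesis partner, keeps C13 out of competing six- or seven-membered ring closures.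

Step 13
Reactants: 19 (1R,2Z,5Z,9R,10S)-10-(1-bromoethenyl)-3-methyl-7-methylidene-9-(triethylsilyloxy)cyclodeca-2,5-dien-1-ol
Product: 20 (3aS,4R,7Z,10Z,11aR)-10-methyl-3,6-dimethylidene-4-(triethylsilyloxy)-3a,4,5,6,9,11a-hexahydrocyclodeca[b]furan-2(3H)-one
Conditions: Pd(PPh3)4 (10 mol %), CO (1 atm), Et3N, MeCN, 65 °C
Reagents that add atoms: carbon monoxide [C-]#[O+]
Why: Palladium-catalysed carbonylative lactonisation, in which zerovalent palladium adds oxidatively to the C11–Br bond, CO inserts and the C6 hydroxyl captures the acylpalladium, closes ring B with the exocyclic methylene already in place, and because C8 is still silylated only the lactone to O6 can form.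

Step 14
Reactants: 20 (3aS,4R,7Z,10Z,11aR)-10-methyl-3,6-dimethylidene-4-(triethylsilyloxy)-3a,4,5,6,9,11a-hexahydrocyclodeca[b]furan-2(3H)-one
Product: 21 (3aR,4R,7Z,10Z,11aR)-4-hydroxy-10-methyl-3,6-dimethylidene-3a,4,5,6,9,11a-hexahydrocyclodeca[b]furan-2(3H)-one
Conditions: HF·pyridine, pyridine, THF, 0 °C
Reagents that add atoms: none
Why: Fluoride cleavage of the triethylsilyl ether under buffered, non-basic conditions should leave the α-methylene lactone intact and give no opening for translactonisation to O8.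

Step 15
Reactants: 21 (3aR,4R,7Z,10Z,11aR)-4-hydroxy-10-methyl-3,6-dimethylidene-3a,4,5,6,9,11a-hexahydrocyclodeca[b]furan-2(3H)-one
Product: 22 [(3aR,4R,7Z,10Z,11aR)-10-methyl-3,6-dimethylidene-2-oxo-3a,4,5,6,9,11a-hexahydrocyclodeca[b]furan-4-yl] 2-methylprop-2-enoate
Conditions: methacrylic anhydride, Et3N, DMAP (cat), CH2Cl2, 0 °C to rt
Reagents that add atoms: methacrylic anhydride C=C(C)C(=O)OC(=O)C(C)=C
Why: DMAP-catalysed acylation of the secondary alcohol installs the methacrylate with retention at C8.

Step 16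
Reactants: 22 [(3aR,4R,7Z,10Z,11aR)-10-methyl-3,6-dimethylidene-2-oxo-3a,4,5,6,9,11a-hexahydrocyclodeca[b]furan-4-yl] 2-methylprop-2-enoate
Product: 24 [(3aR,4R,6E,8S,10Z,11aR)-8-acetyloxy-6-(acetyloxymethyl)-10-methyl-3-methylidene-2-oxo-3a,4,5,8,9,11a-hexahydrocyclodeca[b]furan-4-yl] 2-methylprop-2-enoate, via acetoxy π-allylpalladium acetate 23 (not isolated)
Conditions: Pd(OAc)2 (5 mol %), p-benzoquinone (20 mol %), MnO2 (1.5 equiv), LiOAc, AcOH, 25 °C, no chloride
Reagents that add atoms: acetic acid CC(=O)O; lithium acetate [Li+].CC(=O)[O-]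
Why: Palladium-catalysed oxidative 1,4-diacetoxylation of a conjugated diene, known for cyclic and open-chain 1,3-dienes and applied here to a ring diene with one exocyclic double bond: divalent palladium binds the C14=C10–C1=C2 unit, acetate adds from outside to the terminal methylene C14, and C10, C1 and C2 flatten into the π-allyl complex 23. Benzoquinone then coordinates and, with no chloride present, the palladium-bound acetate migrates to the allyl terminus C2 on the metal-bearing face, which forms the second C–O bond, moves the alkene to C1=C10 and releases zerovalent palladium that benzoquinone reoxidises, MnO2 regenerating the quinone. No ring is closed. The single new stereocentre C2 is controlled by the face of the diene that palladium takes: the C8 methacrylate lies on the β face, palladium is expected on the α face, and cis migration then gives the 2α-acetate (2S). The step needs 1,4- rather than 1,2-addition, secured because the other allyl terminus C10 is fully substituted, and a ring-cis C1=C10 bond (C14 trans to C2), secured because in 23 the two anti positions are taken by the ring carbons C9 and C3, which the ring ties together, while C14 is syn. It also needs the diene to react alone, which should hold because the methacrylate and the α-methylene lactone are electron-poor and the trisubstituted C4=C5 bond is isolated.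

Step 17
Reactants: 24 [(3aR,4R,6E,8S,10Z,11aR)-8-acetyloxy-6-(acetyloxymethyl)-10-methyl-3-methylidene-2-oxo-3a,4,5,8,9,11a-hexahydrocyclodeca[b]furan-4-yl] 2-methylprop-2-enoate
Product: 25 [(3aR,4R,6E,8S,10Z,11aR)-8-acetyloxy-6-(hydroxymethyl)-10-methyl-3-methylidene-2-oxo-3a,4,5,8,9,11a-hexahydrocyclodeca[b]furan-4-yl] 2-methylprop-2-enoate (CNP0138477.1)
Conditions: Candida antarctica lipase B (immobilised), phosphate buffer pH 7–acetone, 30 °C
Reagents that add atoms: none
Why: Lipase-catalysed hydrolysis should remove the unhindered primary allylic acetate much faster than the secondary C2 acetate, the hindered C8 methacrylate or the lactone, and avoids any base that would add to the α-methylene lactone.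

**Compound list**

1 | (S)-glycidol, (2S)-oxiran-2-ylmethanol | OC[C@H]1CO1 | starting material
2 | lithium acetylide–ethylenediamine complex | [Li]C#C.NCCN | starting material
3 | (2R)-pent-4-yne-1,2-diol | OC[C@H](O)CC#C | intermediate
4 | (4R)-4,5-bis(triethylsilyloxy)pent-1-yne | CC[Si](CC)(CC)OC[C@H](O[Si](CC)(CC)CC)CC#C | intermediate
5 | (2R)-2-(triethylsilyloxy)pent-4-ynal | O=C[C@H](O[Si](CC)(CC)CC)CC#C | intermediate
6 | ethyl 2-bromo-2-(triphenyl-λ5-phosphanylidene)acetate | CCOC(=O)C(Br)=P(c1ccccc1)(c1ccccc1)c1ccccc1 | starting material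
7 | ethyl (2Z,4R)-2-bromo-4-(triethylsilyloxy)hept-2-en-6-ynoate | CCOC(=O)/C(Br)=C/[C@H](O[Si](CC)(CC)CC)CC#C | intermediate
8 | (2Z,4R)-2-bromo-4-(triethylsilyloxy)hept-2-en-6-yn-1-ol | OC/C(Br)=C/[C@H](O[Si](CC)(CC)CC)CC#C | intermediate
9 | (4R,5Z)-6,7-dibromo-4-(triethylsilyloxy)hept-5-en-1-yne | BrC/C(Br)=C/[C@H](O[Si](CC)(CC)CC)CC#C | intermediate
10 | but-2-yn-1-ol | CC#CCO | starting material
11 | sodium 2,2-bis(2-methoxyethoxy)-3-methyl-2,5-dihydro-1,2-oxaluminol-2-uide (cyclic alkenylaluminate) | CC1=CCO[Al-]1(OCCOC)OCCOC.[Na+] | intermediate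
12 | (2Z)-3-iodobut-2-en-1-ol | C/C(I)=C/CO | intermediate
13 | allyltributylstannane | C=CC[Sn](CCCC)(CCCC)CCCC | starting material
14 | (2Z)-3-methylhexa-2,5-dien-1-ol | C=CC/C(C)=C\CO | intermediate
15 | (2Z)-3-methylhexa-2,5-dienal | C=CC/C(C)=C\C=O | intermediate
16 | [(2Z,4R)-2-bromo-4-(triethylsilyloxy)hept-2-en-6-yn-1-yl]chromium dichloride (solvent ligands omitted) | Cl[Cr](Cl)C/C(Br)=C/[C@H](O[Si](CC)(CC)CC)CC#C | intermediate
17 | (4Z,6R,7S,8R)-7-(1-bromoethenyl)-4-methyl-8-(triethylsilyloxy)undeca-1,4-dien-10-yn-6-ol | C#CC[C@@H](O[Si](CC)(CC)CC)[C@@H](C(Br)=C)[C@H](O)/C=C(C)\CC=C | intermediate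
18 | (4Z,6R,7S,8R)-7-(1-bromoethenyl)-4-methyl-10-methylidene-8-(triethylsilyloxy)dodeca-1,4,11-trien-6-ol | C=CC(=C)C[C@@H](O[Si](CC)(CC)CC)[C@@H](C(Br)=C)[C@H](O)/C=C(C)\CC=C | intermediate
19 | (1R,2Z,5Z,9R,10S)-10-(1-bromoethenyl)-3-methyl-7-methylidene-9-(triethylsilyloxy)cyclodeca-2,5-dien-1-ol | CC[Si](CC)(CC)O[C@@H]1CC(=C)/C=C\C/C(C)=C\[C@@H](O)[C@@H]1C(Br)=C | intermediate
20 | (3aS,4R,7Z,10Z,11aR)-10-methyl-3,6-dimethylidene-4-(triethylsilyloxy)-3a,4,5,6,9,11a-hexahydrocyclodeca[b]furan-2(3H)-one | CC[Si](CC)(CC)O[C@@H]1CC(=C)/C=C\C/C(C)=C\[C@H]2OC(=O)C(=C)[C@@H]21 | intermediate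
21 | (3aR,4R,7Z,10Z,11aR)-4-hydroxy-10-methyl-3,6-dimethylidene-3a,4,5,6,9,11a-hexahydrocyclodeca[b]furan-2(3H)-one | O[C@@H]1CC(=C)/C=C\C/C(C)=C\[C@H]2OC(=O)C(=C)[C@@H]21 | intermediate
22 | [(3aR,4R,7Z,10Z,11aR)-10-methyl-3,6-dimethylidene-2-oxo-3a,4,5,6,9,11a-hexahydrocyclodeca[b]furan-4-yl] 2-methylprop-2-enoate (diene lactone, precursor of the key step) | C=C(C)C(=O)O[C@@H]1CC(=C)/C=C\C/C(C)=C\[C@H]2OC(=O)C(=C)[C@@H]21 | intermediate
23 | acetoxy π-allylpalladium acetate of 22 (acetate on C14, palladium over C10–C1–C2 on the α face; drawn as its C2-bound σ-allyl form) | C=C(C)C(=O)O[C@@H]1C/C(COC(C)=O)=C\[C@@H]([Pd]OC(C)=O)C/C(C)=C\[C@H]2OC(=O)C(=C)[C@@H]21 | intermediate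
24 | [(3aR,4R,6E,8S,10Z,11aR)-8-acetyloxy-6-(acetyloxymethyl)-10-methyl-3-methylidene-2-oxo-3a,4,5,8,9,11a-hexahydrocyclodeca[b]furan-4-yl] 2-methylprop-2-enoate (C14 acetate of the target) | C=C(C)C(=O)O[C@@H]1C/C(COC(C)=O)=C\[C@@H](OC(C)=O)C/C(C)=C\[C@H]2OC(=O)C(=C)[C@@H]21 | intermediate
25 | [(3aR,4R,6E,8S,10Z,11aR)-8-acetyloxy-6-(hydroxymethyl)-10-methyl-3-methylidene-2-oxo-3a,4,5,8,9,11a-hexahydrocyclodeca[b]furan-4-yl] 2-methylprop-2-enoate (CNP0138477.1) | C=C(C)C(=O)O[C@@H]1C/C(CO)=C\[C@@H](OC(C)=O)C/C(C)=C\[C@H]2OC(=O)C(=C)[C@@H]21 | target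

**Step count and risk**

Total steps: 17. Longest linear sequence: 14 steps (steps 1–6, then 10–17).

The three steps most likely to fail are step 16, step 12 and step 10, in that order.

For step 16, palladium may bind the twisted ring diene mainly on the β face, next to the C8 ester, so that chloride-free migration would deliver acetate to the wrong face of C2; slow reaction of the non-planar diene and some 1,2-addition are lesser concerns. The fallback sets out from 22 and comes back at 24. Palladium-catalysed 1,4-acetoxychlorination (Pd(OAc)2, benzoquinone, LiCl, LiOAc, AcOH), in which chloride attacks C2 from outside and anti to the metal, should give the 14-acetoxy-2α-chloride F1. Replacement of the allylic chloride by acetate with net retention (Pd(PPh3)4, LiOAc, LiCl, THF; ionisation and external attack are both anti to zerovalent palladium) then leads to 24. The configuration at C2 is in this way decoupled from the migration step.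

For step 12, closure of a ten-membered carbocycle from a flexible open chain may lose out to oligomerisation, or may give a trans C1=C2 bond. The fallback sets out from 17 and comes back at 20; it closes ring B first, so that C5 and C8 are held on a trans-disubstituted five-membered ring before ring A is formed. Carbonylative lactonisation of 17 (Pd(PPh3)4, CO, Et3N, MeCN) should give the monocyclic α-methylene lactone F2. Conjugate addition of benzeneselenol (PhSeSePh, NaBH4, EtOH, AcOH) masks the exocyclic methylene as the selenide F3, so that only the wanted alkenes can meet the catalyst. Ethylene cross-metathesis as in step 11 gives the triene F4, and ring-closing metathesis as in step 12 gives the bicyclic selenide F5. Oxidation with H2O2 and pyridine at 0 °C and selenoxide elimination restore the methylene group and give 20.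

For step 10, the anti relationship of C6 and C7 is the usual outcome of this coupling, but the aldehyde may instead add to the allyl face anti to the silyloxy group, which would set C7 and C6 wrongly with respect to C8. The fallback sets out from 2 (with 6 and 15 as before) and comes back at 22; it uses the enantiomeric bromide and inverts C8 at the end. (R)-Glycidol F6 is taken through steps 1 to 6 to give diol F7, bis-silyl ether F8, aldehyde F9, bromo ester F10, allylic alcohol F11 and dibromide F12. The chromium coupling with 15, now anti to the silyloxy group, should give adduct F13 with the target configuration at C6 and C7 and the opposite one at C8. Steps 11 to 14 then give triene F14, carbocycle F15, lactone F16 and the 8α-alcohol F17. Mitsunobu esterification with methacrylic acid (PPh3, diisopropyl azodicarboxylate, toluene, 0 °C) installs the ester with inversion at C8 and gives 22.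

Further compounds

F1 | step 16 | [(3aR,4R,6E,8S,10Z,11aR)-6-(acetyloxymethyl)-8-chloro-10-methyl-3-methylidene-2-oxo-3a,4,5,8,9,11a-hexahydrocyclodeca[b]furan-4-yl] 2-methylprop-2-enoate | C=C(C)C(=O)O[C@@H]1C/C(COC(C)=O)=C\[C@@H](Cl)C/C(C)=C\[C@H]2OC(=O)C(=C)[C@@H]21
F2 | step 12 | (4S,5R)-3-methylidene-5-[(1Z)-2-methylpenta-1,4-dien-1-yl]-4-[(1R)-1-(triethylsilyloxy)but-3-yn-1-yl]oxolan-2-one | C#CC[C@@H](O[Si](CC)(CC)CC)[C@H]1C(=C)C(=O)O[C@@H]1/C=C(C)\CC=C
F3 | step 12 | (4S,5R)-5-[(1Z)-2-methylpenta-1,4-dien-1-yl]-3-[(phenylselanyl)methyl]-4-[(1R)-1-(triethylsilyloxy)but-3-yn-1-yl]oxolan-2-one (either configuration at C3) | C#CC[C@@H](O[Si](CC)(CC)CC)[C@H]1C(C[Se]c2ccccc2)C(=O)O[C@@H]1/C=C(C)\CC=C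
F4 | step 12 | (4S,5R)-5-[(1Z)-2-methylpenta-1,4-dien-1-yl]-4-[(1R)-3-methylidene-1-(triethylsilyloxy)pent-4-en-1-yl]-3-[(phenylselanyl)methyl]oxolan-2-one | C=CC(=C)C[C@@H](O[Si](CC)(CC)CC)[C@H]1C(C[Se]c2ccccc2)C(=O)O[C@@H]1/C=C(C)\CC=C
F5 | step 12 | (3aS,4R,7Z,10Z,11aR)-10-methyl-6-methylidene-3-[(phenylselanyl)methyl]-4-(triethylsilyloxy)-3a,4,5,6,9,11a-hexahydrocyclodeca[b]furan-2(3H)-one | CC[Si](CC)(CC)O[C@@H]1CC(=C)/C=C\C/C(C)=C\[C@H]2OC(=O)C(C[Se]c3ccccc3)[C@@H]21
F6 | step 10 | (R)-glycidol, (2R)-oxiran-2-ylmethanol | OC[C@@H]1CO1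
F7 | step 10 | (2S)-pent-4-yne-1,2-diol | OC[C@@H](O)CC#C
F8 | step 10 | (4S)-4,5-bis(triethylsilyloxy)pent-1-yne | CC[Si](CC)(CC)OC[C@@H](O[Si](CC)(CC)CC)CC#C
F9 | step 10 | (2S)-2-(triethylsilyloxy)pent-4-ynal | O=C[C@@H](O[Si](CC)(CC)CC)CC#C
F10 | step 10 | ethyl (2Z,4S)-2-bromo-4-(triethylsilyloxy)hept-2-en-6-ynoate | CCOC(=O)/C(Br)=C/[C@@H](O[Si](CC)(CC)CC)CC#C
F11 | step 10 | (2Z,4S)-2-bromo-4-(triethylsilyloxy)hept-2-en-6-yn-1-ol | OC/C(Br)=C/[C@@H](O[Si](CC)(CC)CC)CC#C
F12 | step 10 | (4S,5Z)-6,7-dibromo-4-(triethylsilyloxy)hept-5-en-1-yne | BrC/C(Br)=C/[C@@H](O[Si](CC)(CC)CC)CC#C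
F13 | step 10 | (4Z,6R,7S,8S)-7-(1-bromoethenyl)-4-methyl-8-(triethylsilyloxy)undeca-1,4-dien-10-yn-6-ol | C#CC[C@H](O[Si](CC)(CC)CC)[C@@H](C(Br)=C)[C@H](O)/C=C(C)\CC=C
F14 | step 10 | (4Z,6R,7S,8S)-7-(1-bromoethenyl)-4-methyl-10-methylidene-8-(triethylsilyloxy)dodeca-1,4,11-trien-6-ol | C=CC(=C)C[C@H](O[Si](CC)(CC)CC)[C@@H](C(Br)=C)[C@H](O)/C=C(C)\CC=C
F15 | step 10 | (1R,2Z,5Z,9S,10S)-10-(1-bromoethenyl)-3-methyl-7-methylidene-9-(triethylsilyloxy)cyclodeca-2,5-dien-1-ol | CC[Si](CC)(CC)O[C@H]1CC(=C)/C=C\C/C(C)=C\[C@@H](O)[C@@H]1C(Br)=C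
F16 | step 10 | (3aS,4S,7Z,10Z,11aR)-10-methyl-3,6-dimethylidene-4-(triethylsilyloxy)-3a,4,5,6,9,11a-hexahydrocyclodeca[b]furan-2(3H)-one | CC[Si](CC)(CC)O[C@H]1CC(=C)/C=C\C/C(C)=C\[C@H]2OC(=O)C(=C)[C@@H]21
F17 | step 10 | (3aR,4S,7Z,10Z,11aR)-4-hydroxy-10-methyl-3,6-dimethylidene-3a,4,5,6,9,11a-hexahydrocyclodeca[b]furan-2(3H)-one | O[C@H]1CC(=C)/C=C\C/C(C)=C\[C@H]2OC(=O)C(=C)[C@@H]21
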